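## Structural features

Compound 10 is a pentabrominated diphenyl ether: two benzene rings joined by a single oxygen between C6 of ring A and C1' of ring B, with no chain and no stereocenter. Ring A carries OMe at C1, Br at C2 and C4 and the bridging oxygen at C6, whereas ring B carries the bridging oxygen at C1', Br at C2', C4' and C5' and a free hydroxyl at C6'. In ring A both bromines are ortho and para to the C1 oxygen and meta to the C6 oxygen; in ring B the C6' hydroxyl has a bromine ortho to it at C5' but hydrogen para to it at C3', so ring B cannot be brominated after the ether is made, and ring A can only be brominated while its C1 oxygen is a free hydroxyl. The five C–Br bonds rule out low-valent metals, most organometallic reagents and reducing conditions. The electron-poor diaryl ether next to a phenol is sensitive to hot base (aryl migration between oxygens, closure to a dibenzodioxin), and the formyl group carried in the intermediates is a further fragile point. The real difficulty is to make an ether oxygen flanked by three ortho substituents without metal-mediated coupling, and to keep the two phenolic oxygens distinct. The key step uses the C1 oxygen with its neighbouring C6 oxygen and the bromines at C2 and C4: a 2-aryloxycyclohexanone gives exactly this array on dehydrogenation and bromination, the carbonyl carbon becoming C1 and the ether-bearing α-carbon becoming C6.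

## Logic of the disconnections

10 to 8 (through 9). The C6'–O bond of the ring B hydroxyl is cut and replaced by a C6'–C bond to a formyl carbon. The reason is that the two oxygens that must end up different are then never free phenols at the same time, and the formyl group also deactivates ring B towards bromination. The gain is that no protecting group is needed on ring B. The demand is that aryl migration must beat hydride migration in the peracid oxidation of an electron-poor, doubly ortho-substituted aldehyde.

8 to 7. The O–CH3 bond at C1 is cut. The C1 oxygen must be a free hydroxyl while ring A is brominated, so the methyl group can only follow the key step, and it must precede release of the ring B hydroxyl. The gain is that 7 is the direct product of the key step. The demand is alkylation mild enough that the phenoxide of 7 does not attack ring B.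

7 to 5 (through 6). The C2–Br and C4–Br bonds are cut and ring A is returned to a saturated ketone, with C1 as the carbonyl carbon and C6 as an sp3 carbon bearing the ether oxygen. This turns a hindered diaryl ether into an alkyl aryl ether, and the position of the ketone fixes where the hydroxyl and both bromines appear. The gain is that all four substituents of ring A trace back to one six-carbon ketone. The demand is that one reagent must dehydrogenate and brominate ring A without touching the formyl group or ring B and without expelling the aryloxy group.

5 to 2 and 3. The O–C6 bond is cut at the saturated carbon. An α-halo ketone is strongly activated towards SN2 displacement, and the phenoxide of 2 is a stabilized, weakly basic nucleophile. The gain is two simple pieces. The demand is a base too weak to enolize the new ketone, because its α-CH lies within reach of the ortho formyl group (aldol addition). The formyl group is left unprotected in 5, since an acetal would be cleaved by the acid released in step 3 and would only add steps.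

2 to 1. The C2'–Br and C4'–Br bonds are cut. In 1 the hydroxyl, the formyl group and the bromine already present all direct to these two carbons. Introducing the formyl carbon last, onto a ring that already carries all three bromines, was set aside as less secure on so deactivated a ring. The gain is a purchasable starting material. The demand is only control of stoichiometry.

## Other disconnections considered

Alternative 1: The cut runs through ring B at C1'–C2' and C4'–C5'. It leads back to 1-(3,5-dibromo-2-methoxyphenoxy)propan-2-one A1 and sodium nitromalonaldehyde A2, Na[OCH=C(NO2)CHO]. In the forward step the two α-carbons of A1 would condense with the two formyl groups of A2 in aqueous NaOH and give 2-(3,5-dibromo-2-methoxyphenoxy)-4-nitrophenol A3. In A3 the former ketone carbonyl is the C6' hydroxyl and the nitro group sits at C3'. Reduction of A3 to the amine, tribromination at C2', C4' and C5' (ortho to the amine and ortho to the hydroxyl), and reductive removal of the diazonium group would complete ring B.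
- In favour: the C6' oxygen arrives at the phenol level, so no formyl group and no peracid step is needed on ring B; here the alternative is better than the chosen plan. The ether of A1 is made by SN2 at a primary carbon, which is also better than displacement on the secondary halide 3. Ring A carries its methyl ether from the start, and aromatization by dehydration is mechanistically at least as secure as repeated bromination and elimination.
- Against: A1 requires 3,5-dibromo-2-methoxyphenol A4, and A4 would itself need a methylation and a peracid oxidation of an aldehyde precursor, so the peracid step is moved, not removed. A2 is an impact-sensitive salt. The para-aminophenol stage reached from A3 is prone to oxidation to a quinone imine during bromination, and its diazotization tends towards a quinone diazide.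
- Comparison: about eight steps against five, with three redox operations spent on a nitrogen that does not appear in 10.

Alternative 2: The cut runs through ring A at C5–C6 and C2–C3. It leads back to 1-[3,4,6-tribromo-2-(1,3-dioxolan-2-yl)phenoxy]propan-2-one A5, derived from 2, and bromomalonaldehyde A6. A double condensation of A5 with A6 (NaOH or piperidinium acetate) would close ring A as 4-bromo-2-[3,4,6-tribromo-2-(1,3-dioxolan-2-yl)phenoxy]phenol A7. Ortho-bromination of A7 at C2, methylation, acetal cleavage and peracid oxidation would follow.
- In favour: the C4 bromine comes in with the three-carbon unit A6, aromatization needs no oxidant, and the ether of A5 is again formed at a primary carbon. On these three points the alternative equals or betters the chosen plan.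
- Against: A7 holds only one of the two ring A bromines, so an electrophilic bromination of the diaryl ether is still needed. The acetal of A5 is indispensable, because a free ortho formyl group would condense with the ketone α-CH2 to a benzofuran, and this costs a protection and a deprotection. A6 is much less electrophilic than its nitro counterpart and loses bromide in base, so the ring closure is the less established condensation.
- Comparison: about eight steps against five, with no operation of the chosen plan saved.

Alternative 3: Both C–O bonds of ring A are cut (O–C6 and C1–O). Iodine–magnesium exchange on 2,4-dibromo-6-iodophenyl trifluoromethanesulfonate A8 with iPrMgCl would release 3,5-dibromobenzyne A9. The chloromagnesium phenoxide ArOMgCl of 3,4,6-tribromo-2-(1,3-dioxolan-2-yl)phenol A10 would add to A9 at C6. The aryl Grignard left at C1 would be trapped with B(OMe)3 and oxidized in the same pot (H2O2, NaOH) to 2,4-dibromo-6-[3,4,6-tribromo-2-(1,3-dioxolan-2-yl)phenoxy]phenol A11. Methylation of A11, acetal cleavage and peracid oxidation would follow.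
- In favour: it is the most convergent plan and is better than the chosen one on that count. Both ring A bromines are in place in A8 before the ether exists. Regiochemistry follows from the bromine next to the triple bond of A9, which directs the nucleophile to the distal carbon; this is equal to the chosen plan in regiocontrol.
- Against: the exchange must pick the one C–I bond of A8 in a flask that also holds five activated C–Br bonds. The phenoxide of A10 is hindered and of low nucleophilicity, and it competes with iPrMgCl for A9. The aryl Grignard formed after addition has an ortho bromine and can eliminate to a second aryne. The formyl group must be masked in A10 and unmasked after A11.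
- Comparison: seven to eight steps in total with a longest linear sequence of about six, against five, and a key step whose chemoselectivity is less predictable than that of the chosen plan.

Key step: step 3

Remark: 10 has no stereocenter, so racemic 3 is used and the transient stereocenter of 5 needs no control; 1 and 3 are assumed to be purchasable. The substitution patterns of 5 and 7 map position by position onto 10.

## Route

Step 1
Reactants: 1 2-bromo-6-hydroxybenzaldehyde
Product: 2 3,5,6-tribromo-2-hydroxybenzaldehyde
Conditions: Br2 (2.2 equiv), AcOH, 20 to 50 °C
Reagents that add atoms: bromine, BrBr
Why: Electrophilic aromatic bromination; the hydroxyl (ortho/para), the formyl group (meta) and the bromine already present (ortho/para) all direct to the same two carbons, and the remaining CH is meta to the hydroxyl and flanked by two bromines, so the reaction should stop at the tribromide.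

Step 2
Reactants: 2 3,5,6-tribromo-2-hydroxybenzaldehyde; 3 racemic 2-chlorocyclohexanone
Product: 5 racemic 3,5,6-tribromo-2-(2-oxocyclohexyloxy)benzaldehyde, via racemic 2-iodocyclohexanone 4 (not isolated)
Conditions: KHCO3 (1.1 equiv), KI (0.2 equiv), DMF, 45 °C
Reagents that add atoms: none
Why: Finkelstein exchange followed by Williamson-type SN2 O-alkylation at the carbonyl-activated carbon; the acidic phenol 2 should be deprotonated by KHCO3, which is too weak to enolize the product ketone towards the ortho formyl group, and the new stereocenter is formed racemic and is erased in step 3.

Step 3
Reactants: 5 racemic 3,5,6-tribromo-2-(2-oxocyclohexyloxy)benzaldehyde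
Product: 7 3,5,6-tribromo-2-(3,5-dibromo-2-hydroxyphenoxy)benzaldehyde, via 3,5,6-tribromo-2-(2-hydroxyphenoxy)benzaldehyde 6 (not isolated)
Conditions: Br2 (4.2 equiv), anhydrous AcOH, 5 added slowly at 20 °C, then 70 °C, dark
Reagents that add atoms: bromine, BrBr
Why: HBr-catalysed enolization of 5 and α-bromination, each followed by loss of HBr, should introduce two double bonds at the cost of two equivalents of Br2, and the resulting cyclohexadienone tautomerizes to phenol 6; bromination at the ether-bearing carbon is productive as well, since the α-bromo ether can ionize and lose a β-proton to give the 2-aryloxy enone. The free hydroxyl of 6 then directs two fast electrophilic brominations to its open para and ortho positions (C4 and C2), the other ortho position (C6) being occupied by the aryloxy group, so that four equivalents of Br2 are consumed and six of HBr are released. The closest known reaction type is the bromine-mediated dehydrogenative aromatization of cyclohexanones and cyclohexenones to bromophenols. No ring is closed, because the six carbons of ring A are already cyclic in 5, and no stereocenter is formed; the only stereocenter of 5 disappears. The step needs selectivity between the rings and towards the formyl group: ring B is deactivated by three bromines and the formyl group, and a hindered aldehyde without α-hydrogen should not be oxidized by Br2 in anhydrous AcOH in the dark. Slow addition of 5 to the Br2 solution keeps the halogen in excess, so that each enol is brominated before it can add to the ortho formyl group in an acid-catalysed aldol reaction. Over-bromination of ring A is limited by stoichiometry, since the positions left after two brominations are meta to the hydroxyl.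

Step 4
Reactants: 7 3,5,6-tribromo-2-(3,5-dibromo-2-hydroxyphenoxy)benzaldehyde
Product: 8 3,5,6-tribromo-2-(3,5-dibromo-2-methoxyphenoxy)benzaldehyde
Conditions: MeI (1.5 equiv), K2CO3 (1.5 equiv), acetone, 20 °C
Reagents that add atoms: iodomethane, CI
Why: Williamson O-methylation of an acidic dibromophenol; at room temperature with excess MeI the phenoxide should be trapped faster than it can attack ring B, and the aldehyde has no α-hydrogen to react with carbonate.

Step 5
Reactants: 8 3,5,6-tribromo-2-(3,5-dibromo-2-methoxyphenoxy)benzaldehyde
Product: 10 2,3,5-tribromo-6-(3,5-dibromo-2-methoxyphenoxy)phenol, via 3,5,6-tribromo-2-(3,5-dibromo-2-methoxyphenoxy)phenyl formate 9 (not isolated)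
Conditions: mCPBA (1.5 equiv), KH2PO4, CH2Cl2, 20 °C; then HCl (cat.), MeOH, 20 °C
Reagents that add atoms: mCPBA, O=C(OO)c1cccc(Cl)c1
Why: Baeyer–Villiger (Dakin-type) oxidation; the peracid adds to the formyl group and the aryl group, assisted by the lone pair of the ortho aryloxy oxygen, should migrate to oxygen in the Criegee intermediate to give formate 9, which acid-catalysed transesterification with methanol cleaves to 10 without touching either ether.

## Compound list

1 | 2-bromo-6-hydroxybenzaldehyde | O=Cc1c(O)cccc1Br | starting material
2 | 3,5,6-tribromo-2-hydroxybenzaldehyde | O=Cc1c(O)c(Br)cc(Br)c1Br | intermediate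
3 | racemic 2-chlorocyclohexanone | O=C1CCCCC1Cl | starting material
4 | racemic 2-iodocyclohexanone | O=C1CCCCC1I | intermediate (not isolated)
5 | racemic 3,5,6-tribromo-2-(2-oxocyclohexyloxy)benzaldehyde | O=Cc1c(OC2CCCCC2=O)c(Br)cc(Br)c1Br | intermediate
6 | 3,5,6-tribromo-2-(2-hydroxyphenoxy)benzaldehyde | O=Cc1c(Oc2ccccc2O)c(Br)cc(Br)c1Br | intermediate (not isolated)
7 | 3,5,6-tribromo-2-(3,5-dibromo-2-hydroxyphenoxy)benzaldehyde | O=Cc1c(Oc2cc(Br)cc(Br)c2O)c(Br)cc(Br)c1Br | intermediate
8 | 3,5,6-tribromo-2-(3,5-dibromo-2-methoxyphenoxy)benzaldehyde | COc1c(Br)cc(Br)cc1Oc1c(Br)cc(Br)c(Br)c1C=O | intermediate
9 | 3,5,6-tribromo-2-(3,5-dibromo-2-methoxyphenoxy)phenyl formate | COc1c(Br)cc(Br)cc1Oc1c(Br)cc(Br)c(Br)c1OC=O | intermediate (not isolated)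
10 | 2,3,5-tribromo-6-(3,5-dibromo-2-methoxyphenoxy)phenol | COc1c(Br)cc(Br)cc1Oc1c(Br)cc(Br)c(Br)c1O | target

## Step count and risk

Total step count: 5. Longest linear sequence: 5 (1 to 2 to 5 to 7 to 8 to 10).

Step 3 (key step). The most likely failure is loss of the ring B aryloxy group: if bromination at the ether-bearing carbon is followed by solvolysis of the α-bromo ether instead of elimination, the ether link is severed. A second possibility is stalling at bromo enones if dehydrobromination is slow.
Fallback: it sets out from 2 and returns to the route at 8, replacing steps 2 to 4 by a metal-free O-arylation. Ortho-iodination of purchased 2,4-dibromophenol (N-iodosuccinimide, TsOH cat., MeCN) should give 2,4-dibromo-6-iodophenol F1. Methylation of F1 (MeI, K2CO3, acetone) gives 1,5-dibromo-3-iodo-2-methoxybenzene F2. One-pot oxidation of F2 with mCPBA and TsOH in MeCN, then addition of 1,3,5-trimethoxybenzene, gives (3,5-dibromo-2-methoxyphenyl)(2,4,6-trimethoxyphenyl)iodonium 4-methylbenzenesulfonate F3. The phenoxide of 2 (K2CO3, MeCN, 60 °C) should take up the dibromomethoxyphenyl group of F3, the trimethoxyphenyl group serving as the non-transferred ligand, and give 8 directly. No enolizable ketone and no excess bromine meet the formyl group on this path.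

Step 2. The most likely failure is intramolecular aldol addition of the new ketone, through its ether-bearing α-carbon, to the ortho formyl group. Slow displacement at a secondary carbon by a hindered, weakly nucleophilic phenoxide is the second concern.
Fallback: it sets out from 2 and returns at 5. Phenol 2 opens cyclohexene oxide (excess epoxide, Cs2CO3 cat., DMF, 90 °C) to racemic trans-3,5,6-tribromo-2-(2-hydroxycyclohexyloxy)benzaldehyde F4. F4 has no enolizable carbonyl, and Dess–Martin periodinane (CH2Cl2, 20 °C) then oxidizes its secondary alcohol to 5 without base.

Step 5. The most likely failure is hydride migration instead of aryl migration in the Criegee intermediate, because ring B is electron-poor; this would lead to the benzoic acid instead of the formate.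
Fallback: it sets out from 8 and returns at 10, removing hydrogen as a competing migrating group. Addition of MeMgBr (THF, −78 to 0 °C; too slow in halogen–magnesium exchange to disturb the C–Br bonds) gives racemic 1-[3,5,6-tribromo-2-(3,5-dibromo-2-methoxyphenoxy)phenyl]ethan-1-ol F5. Dess–Martin oxidation of F5 gives 1-[3,5,6-tribromo-2-(3,5-dibromo-2-methoxyphenoxy)phenyl]ethan-1-one F6. Baeyer–Villiger oxidation of F6 with trifluoroperacetic acid (Na2HPO4, CH2Cl2), in which aryl migrates in preference to methyl, gives 3,5,6-tribromo-2-(3,5-dibromo-2-methoxyphenoxy)phenyl acetate F7. Methanolysis of F7 (HCl cat., MeOH) releases 10.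

## Further compounds

F1 | step 3 | 2,4-dibromo-6-iodophenol | Oc1c(Br)cc(Br)cc1I
F2 | step 3 | 1,5-dibromo-3-iodo-2-methoxybenzene | COc1c(Br)cc(Br)cc1I
F3 | step 3 | (3,5-dibromo-2-methoxyphenyl)(2,4,6-trimethoxyphenyl)iodonium 4-methylbenzenesulfonate | COc1cc(OC)c([I+]c2cc(Br)cc(Br)c2OC)c(OC)c1.Cc1ccc(S(=O)(=O)[O-])cc1
F4 | step 2 | racemic trans-3,5,6-tribromo-2-(2-hydroxycyclohexyloxy)benzaldehyde (one enantiomer drawn) | O=Cc1c(O[C@@H]2CCCC[C@H]2O)c(Br)cc(Br)c1Br
F5 | step 5 | racemic 1-[3,5,6-tribromo-2-(3,5-dibromo-2-methoxyphenoxy)phenyl]ethan-1-ol | COc1c(Br)cc(Br)cc1Oc1c(Br)cc(Br)c(Br)c1C(C)O
F6 | step 5 | 1-[3,5,6-tribromo-2-(3,5-dibromo-2-methoxyphenoxy)phenyl]ethan-1-one | COc1c(Br)cc(Br)cc1Oc1c(Br)cc(Br)c(Br)c1C(C)=O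
F7 | step 5 | 3,5,6-tribromo-2-(3,5-dibromo-2-methoxyphenoxy)phenyl acetate | COc1c(Br)cc(Br)cc1Oc1c(Br)cc(Br)c(Br)c1OC(C)=O
A1 | alternative 1 | 1-(3,5-dibromo-2-methoxyphenoxy)propan-2-one | COc1c(Br)cc(Br)cc1OCC(C)=O
A2 | alternative 1 | sodium nitromalonaldehyde | O=CC(=C[O-])[N+](=O)[O-].[Na+]
A3 | alternative 1 | 2-(3,5-dibromo-2-methoxyphenoxy)-4-nitrophenol | COc1c(Br)cc(Br)cc1Oc1cc([N+](=O)[O-])ccc1O
A4 | alternative 1 | 3,5-dibromo-2-methoxyphenol | COc1c(Br)cc(Br)cc1O
A5 | alternative 2 | 1-[3,4,6-tribromo-2-(1,3-dioxolan-2-yl)phenoxy]propan-2-one | CC(=O)COc1c(Br)cc(Br)c(Br)c1C1OCCO1
A6 | alternative 2 | bromomalonaldehyde | O=CC(Br)C=O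
A7 | alternative 2 | 4-bromo-2-[3,4,6-tribromo-2-(1,3-dioxolan-2-yl)phenoxy]phenol | Oc1ccc(Br)cc1Oc1c(Br)cc(Br)c(Br)c1C1OCCO1
A8 | alternative 3 | 2,4-dibromo-6-iodophenyl trifluoromethanesulfonate | O=S(=O)(Oc1c(Br)cc(Br)cc1I)C(F)(F)F
A9 | alternative 3 | 3,5-dibromobenzyne | BrC1=CC(Br)=CC#C1
A10 | alternative 3 | 3,4,6-tribromo-2-(1,3-dioxolan-2-yl)phenol | Oc1c(Br)cc(Br)c(Br)c1C1OCCO1
A11 | alternative 3 | 2,4-dibromo-6-[3,4,6-tribromo-2-(1,3-dioxolan-2-yl)phenoxy]phenol | Oc1c(Br)cc(Br)cc1Oc1c(Br)cc(Br)c(Br)c1C1OCCO1
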